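**Plan**
1. Cuts: the ring B C3'–butanoyl bond and the two benzyl ether O–C bonds are removed first. Ring A is then opened at two bonds at once, C5–C6 and C1–C2, which separates a ring B propanoate (C1, C6 and the CH2 bridge) from 3,3-dimethyl-6-propylpyran-2,4-dione.
2. Enabling feature: ring A (C1 carbonyl, C2 with butanoyl, C3, C4 as CMe2, C5, C6 with the bridge) is a 2-acyl-1,3,5-trione. C3–C4–C5 is a dimethylmalonyl unit and C2 with its butanoyl group is a 1,3-diketone, which can be stored as the enol-lactone half of the pyranone and released by acyl transfer.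
3. Forward: the pyranone ring is closed from pentan-2-one and dimethylmalonyl dichloride; the propanoate chain is grown on 2,4,6-trihydroxybenzaldehyde; the halves are joined and ring A is closed as a carbocycle in one flask; debenzylation and C-butanoylation of ring B end the route.
4. Stereochemistry: the target has no stereocentre. The E alkene of 10 and the racemic carbon of 12 disappear in the steps that follow them.

Key step: step 7

Remark: ring A compounds are written in the enol form used in the target SMILES; the tautomers interconvert freely and are treated as one compound. Ring B positions are C1' (bridge) to C6'.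

**Step 1**
Reactants: 1 pentan-2-one
Product: 2 trimethyl(pent-1-en-2-yloxy)silane
Conditions: LiN(i-Pr)2 (commercial solution), THF, −78 °C; Me3SiCl, −78 → 20 °C; distillation
Reagents that add atoms: chlorotrimethylsilane, C[Si](C)(C)Cl
Why: Kinetic deprotonation of a methyl ketone by a hindered amide base at −78 °C removes the less substituted α-proton, and O-silylation of the lithium enolate fixes the terminal enol ether (kinetic silyl enol ether formation).

**Step 2**
Reactants: 2 trimethyl(pent-1-en-2-yloxy)silane; 3 dimethylmalonyl dichloride
Product: 5 3,3-dimethyl-6-propyl-2H-pyran-2,4(3H)-dione, via 2,2-dimethyl-3,5-dioxooctanoyl chloride 4 (not isolated)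
Conditions: 3 (1.0 equiv), ZnCl2 (10 mol%), CH2Cl2–Et2O, 0 °C; 2 added slowly, 0 → 20 °C; Et3N (1.1 equiv), 0 °C; non-aqueous work-up, distillation
Reagents that add atoms: none
Why: Lewis acid-catalysed C-acylation of a silyl enol ether by an acid chloride (1,3-diketone synthesis) gives 4, whose enol oxygen is then acylated by the second acid chloride in a 6-exo-trig lactonisation once triethylamine takes up HCl; the dichloride cannot form a ketene, so only acyl substitution is open to it.

**Step 3**
Reactants: 6 2,4,6-trihydroxybenzaldehyde
Product: 7 2,6-dihydroxy-4-methoxybenzaldehyde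
Conditions: MeI (1.05 equiv), NaHCO3 (1.2 equiv), DMF, 40 °C
Reagents that add atoms: iodomethane, CI
Why: Williamson O-methylation under a weak base: the 4-hydroxyl is the most acidic and is not held in the hydrogen bond to the formyl group, so one equivalent of iodomethane should alkylate it in preference to the two ortho hydroxyls.

**Step 4**
Reactants: 7 2,6-dihydroxy-4-methoxybenzaldehyde
Product: 8 2,6-bis(benzyloxy)-4-methoxybenzaldehyde
Conditions: BnBr (2.4 equiv), K2CO3 (3 equiv), DMF, 60 °C
Reagents that add atoms: benzyl bromide, BrCc1ccccc1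
Why: Williamson etherification; with the stronger base, excess benzyl bromide and heat, both remaining phenols are benzylated.

**Step 5**
Reactants: 8 2,6-bis(benzyloxy)-4-methoxybenzaldehyde; 9 trimethyl phosphonoacetate
Product: 10 methyl (E)-3-[2,6-bis(benzyloxy)-4-methoxyphenyl]prop-2-enoate
Conditions: 9 (1.3 equiv), NaH, THF, 0 °C; then 8, 0 → 45 °C
Reagents that add atoms: none
Why: Horner–Wadsworth–Emmons olefination of an aromatic aldehyde with a stabilised phosphonate anion gives the E cinnamate, whose geometry is irrelevant because the alkene is reduced next.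

**Step 6**
Reactants: 10 methyl (E)-3-[2,6-bis(benzyloxy)-4-methoxyphenyl]prop-2-enoate
Product: 11 methyl 3-[2,6-bis(benzyloxy)-4-methoxyphenyl]propanoate
Conditions: NaBH4 (3 equiv), NiCl2·6H2O (20 mol%), MeOH–THF, 0 → 20 °C
Reagents that add atoms: none
Why: Conjugate reduction of a cinnamate by nickel boride formed from NiCl2 and NaBH4, which saturates the activated alkene but does not cleave aryl benzyl ethers or reduce the ester.

**Step 7**
Reactants: 11 methyl 3-[2,6-bis(benzyloxy)-4-methoxyphenyl]propanoate; 5 3,3-dimethyl-6-propyl-2H-pyran-2,4(3H)-dione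
Product: 13 2-butanoyl-6-{[2,6-bis(benzyloxy)-4-methoxyphenyl]methyl}-3,5-dihydroxy-4,4-dimethylcyclohexa-2,5-dien-1-one, via acyclic triketo ester 12 (not isolated)
Conditions: 11 (2.1 equiv), LiN(i-Pr)2 (2.1 equiv), THF, −78 °C; 5 (1.0 equiv), −78 → −20 °C; MeOH (4 equiv), 0 → 45 °C; 1 M HCl; 13 taken into aqueous Na2CO3 and re-acidified, excess 11 recovered from the organic layer
Reagents that add atoms: none
Why: Proposed new method: the lithium enolate of 11 should add to the lactone carbonyl (C2 of the pyranone, an enol-ester carbonyl of vinylogous-anhydride character) and the adduct should collapse with loss of the 1,3-diketone enolate, which forms the C5–C6 bond of ring A and unmasks the butanoyl ketone from the ring oxygen in 12; the second equivalent of enolate removes the new β-keto ester proton, which is why 2.1 equivalents are used and the excess is expected back as 11. Added methanol then shuttles protons so that the diketone carbon C2 carries the charge while the β-keto ester is neutral, and a 6-exo-trig Claisen (Dieckmann-type) attack of C2 on the methyl ester with loss of methoxide forms C1–C2 and gives ring A as its trione anion, the thermodynamic sink. The closest known reactions are the Fujimoto–Belleau opening of enol lactones by carbon nucleophiles and the base-induced Claisen cyclisation of 3,5,7-trioxoalkanoates to acylphloroglucinols; their union on a 3,3-dimethylpyran-2,4-dione has not been shown. No stereocentre is formed, because C6 ends as an enol carbon and the racemic centre of 12 is lost. The step needs attack at the lactone carbonyl in preference to the vinylogous ester carbonyl C4, to conjugate addition at C6 of the pyranone and to deprotonation of the propyl CH2; this rests on the higher electrophilicity of the enol-ester carbonyl at −78 °C, on the CMe2 group, which blocks enolisation between C3 and C5 and favours closure, and on the reversibility of the competing O-acylation under the equilibrating conditions.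

**Step 8**
Reactants: 13 2-butanoyl-6-{[2,6-bis(benzyloxy)-4-methoxyphenyl]methyl}-3,5-dihydroxy-4,4-dimethylcyclohexa-2,5-dien-1-one
Product: 14 2-butanoyl-6-[(2,6-dihydroxy-4-methoxyphenyl)methyl]-3,5-dihydroxy-4,4-dimethylcyclohexa-2,5-dien-1-one
Conditions: H2 (1 atm), Pd/C (10 wt% Pd), EtOAc–MeOH, 20 °C
Reagents that add atoms: none
Why: Hydrogenolysis of aryl benzyl ethers over palladium on carbon under neutral conditions; the enolised trione of ring A is a vinylogous acid and should not be hydrogenated at atmospheric pressure.

**Step 9**
Reactants: 14 2-butanoyl-6-[(2,6-dihydroxy-4-methoxyphenyl)methyl]-3,5-dihydroxy-4,4-dimethylcyclohexa-2,5-dien-1-one; 15 butyric anhydride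
Product: 16 2-butanoyl-6-[(3-butanoyl-2,6-dihydroxy-4-methoxyphenyl)methyl]-3,5-dihydroxy-4,4-dimethylcyclohexa-2,5-dien-1-one (the target)
Conditions: 15 (1.1 equiv), BF3·OEt2 (5 equiv), 1,4-dioxane, 20 → 45 °C; then H2O–MeOH, 50 °C
Reagents that add atoms: none
Why: Friedel–Crafts C-acylation of a phloroglucinol-type ring promoted by BF3 (O-acylation and Fries-type shift within the boron chelate): the free positions C3' and C5' are equivalent by symmetry, ring A has no free nucleophilic carbon, and the first acyl group deactivates ring B towards a second.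

**Compound list**
1 | pentan-2-one | CCCC(C)=O | starting material
2 | trimethyl(pent-1-en-2-yloxy)silane | C=C(CCC)O[Si](C)(C)C | intermediate
3 | dimethylmalonyl dichloride (2,2-dimethylpropanedioyl dichloride) | CC(C)(C(=O)Cl)C(=O)Cl | starting material
4 | 2,2-dimethyl-3,5-dioxooctanoyl chloride (not isolated) | CCCC(=O)CC(=O)C(C)(C)C(=O)Cl | intermediate
5 | 3,3-dimethyl-6-propyl-2H-pyran-2,4(3H)-dione | CCCC1=CC(=O)C(C)(C)C(=O)O1 | intermediate
6 | 2,4,6-trihydroxybenzaldehyde | O=Cc1c(O)cc(O)cc1O | starting material
7 | 2,6-dihydroxy-4-methoxybenzaldehyde | COc1cc(O)c(C=O)c(O)c1 | intermediate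
8 | 2,6-bis(benzyloxy)-4-methoxybenzaldehyde | COc1cc(OCc2ccccc2)c(C=O)c(OCc2ccccc2)c1 | intermediate
9 | trimethyl phosphonoacetate | COC(=O)CP(=O)(OC)OC | starting material
10 | methyl (E)-3-[2,6-bis(benzyloxy)-4-methoxyphenyl]prop-2-enoate | COC(=O)/C=C/c1c(OCc2ccccc2)cc(OC)cc1OCc1ccccc1 | intermediate
11 | methyl 3-[2,6-bis(benzyloxy)-4-methoxyphenyl]propanoate | COC(=O)CCc1c(OCc2ccccc2)cc(OC)cc1OCc1ccccc1 | intermediate
12 | methyl 2-{[2,6-bis(benzyloxy)-4-methoxyphenyl]methyl}-4,4-dimethyl-3,5,7-trioxodecanoate (racemic, present as its lithium enolate, not isolated) | CCCC(=O)CC(=O)C(C)(C)C(=O)C(Cc1c(OCc2ccccc2)cc(OC)cc1OCc1ccccc1)C(=O)OC | intermediate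
13 | 2-butanoyl-6-{[2,6-bis(benzyloxy)-4-methoxyphenyl]methyl}-3,5-dihydroxy-4,4-dimethylcyclohexa-2,5-dien-1-one | CCCC(=O)C1=C(O)C(C)(C)C(O)=C(Cc2c(OCc3ccccc3)cc(OC)cc2OCc2ccccc2)C1=O | intermediate
14 | 2-butanoyl-6-[(2,6-dihydroxy-4-methoxyphenyl)methyl]-3,5-dihydroxy-4,4-dimethylcyclohexa-2,5-dien-1-one | CCCC(=O)C1=C(O)C(C)(C)C(O)=C(Cc2c(O)cc(OC)cc2O)C1=O | intermediate
15 | butyric anhydride | CCCC(=O)OC(=O)CCC | starting material
16 | 2-butanoyl-6-[(3-butanoyl-2,6-dihydroxy-4-methoxyphenyl)methyl]-3,5-dihydroxy-4,4-dimethylcyclohexa-2,5-dien-1-one | CCCC(=O)C1=C(O)C(C)(C)C(O)=C(Cc2c(O)cc(OC)c(C(=O)CCC)c2O)C1=O | target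

**Step count**
Total: 9 steps. Longest linear sequence: 7 steps (steps 3, 4, 5, 6, 7, 8, 9); the pyranone branch (steps 1 and 2) joins at step 7.

**Steps most likely to fail**

1. Step 7 (proposed new method). The ester enolate may act as a base on the propyl CH2 of 5 or add in conjugate fashion at C6 of the pyranone instead of at the lactone carbonyl. After ring opening, the chain may close through oxygen back to an enol lactone, or by aldol attack of the β-keto ester carbon on the butanoyl ketone, instead of by Claisen attack. Methoxide may also cut the chain next to the CMe2 carbon by retro-Claisen cleavage.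
Fallback (known chemistry), setting out from 8 and returning at 13: ring A is made in the classical way and joined to ring B by reductive alkylation. Commercial benzene-1,3,5-triol is C-butanoylated with 15 and BF3·OEt2 to 1-(2,4,6-trihydroxyphenyl)butan-1-one F1. F1 is methylated twice at one ring carbon (MeI, NaOMe, MeOH) to 2-butanoyl-3,5-dihydroxy-4,4-dimethylcyclohexa-2,5-dien-1-one F2. Aldehyde 8 and F2 are condensed under L-proline catalysis (Knoevenagel) to 2-butanoyl-6-{[2,6-bis(benzyloxy)-4-methoxyphenyl]methylidene}-3-hydroxy-4,4-dimethylcyclohex-2-ene-1,5-dione F3. F3 is reduced in the same flask at the exocyclic alkene by diethyl 2,6-dimethyl-1,4-dihydropyridine-3,5-dicarboxylate (Hantzsch ester) to give 13.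

2. Step 9. Under the Lewis acid the methylene bridge may be cleaved or exchanged by protonation at the electron-rich ipso carbon C1' of ring B. A free ortho phenol may condense with a ring A carbonyl with loss of water to a pyran-fused ring. O-acylation may also fail to be followed by migration to carbon.
Fallback, setting out from 13 and returning at 16: the order of acylation and deprotection is reversed so that no free phenol meets acid. Compound 13 is C-acylated with butanoic acid and (CF3CO)2O in CH2Cl2 at 0 → 20 °C (acylation by the mixed anhydride, the two free positions again being equivalent). A brief K2CO3/MeOH treatment cleaves any enol esters on ring A, giving 2-butanoyl-6-{[2,6-bis(benzyloxy)-3-butanoyl-4-methoxyphenyl]methyl}-3,5-dihydroxy-4,4-dimethylcyclohexa-2,5-dien-1-one F4. Hydrogenolysis of F4 (H2, Pd/C, EtOAc–MeOH) then gives 16.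

3. Step 2. The hindered acid chloride may react slowly at carbon, so that double acylation of two enol ether molecules or hydrolytic opening of the moisture-sensitive enol lactone during isolation takes over. Any internal enol ether carried in 2 would lead to a regioisomeric pyranone.
Fallback, setting out from 3 and 1 and returning at 5: the two acylations are done in separate, classical operations. Dichloride 3 is converted with MeOH and pyridine into dimethyl 2,2-dimethylpropanedioate F5. The kinetic lithium enolate of 1 (2.1 equiv, LiN(i-Pr)2, THF, −78 → 20 °C) is acylated by this non-enolisable diester in a crossed Claisen condensation to methyl 2,2-dimethyl-3,5-dioxooctanoate F6. F6 is cyclised to 5 by heating with catalytic TsOH in toluene while methanol is distilled off (enol lactonisation of a 3,5-dioxo ester).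

**Further compounds**
F1 | step 7 | 1-(2,4,6-trihydroxyphenyl)butan-1-one | CCCC(=O)c1c(O)cc(O)cc1O
F2 | step 7 | 2-butanoyl-3,5-dihydroxy-4,4-dimethylcyclohexa-2,5-dien-1-one | CCCC(=O)C1=C(O)C(C)(C)C(O)=CC1=O
F3 | step 7 | 2-butanoyl-6-{[2,6-bis(benzyloxy)-4-methoxyphenyl]methylidene}-3-hydroxy-4,4-dimethylcyclohex-2-ene-1,5-dione (alkene geometry not defined, erased on reduction) | CCCC(=O)C1=C(O)C(C)(C)C(=O)C(=Cc2c(OCc3ccccc3)cc(OC)cc2OCc2ccccc2)C1=O
F4 | step 9 | 2-butanoyl-6-{[2,6-bis(benzyloxy)-3-butanoyl-4-methoxyphenyl]methyl}-3,5-dihydroxy-4,4-dimethylcyclohexa-2,5-dien-1-one | CCCC(=O)C1=C(O)C(C)(C)C(O)=C(Cc2c(OCc3ccccc3)cc(OC)c(C(=O)CCC)c2OCc2ccccc2)C1=O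
F5 | step 2 | dimethyl 2,2-dimethylpropanedioate | COC(=O)C(C)(C)C(=O)OC
F6 | step 2 | methyl 2,2-dimethyl-3,5-dioxooctanoate | CCCC(=O)CC(=O)C(C)(C)C(=O)OC
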